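Cardopatine is a C2-symmetric trans-1,2-dialkynylcyclobutane, so the plan rests on cutting the C(sp)–C(sp2) bond between an alkyne terminus and C5 of its 2,2'-bithiophene. The key step is a twofold Sonogashira coupling of (1R,2R)-1,2-diethynylcyclobutane with 5-bromo-2,2'-bithiophene. The C2 axis through the midpoints of the C1–C2 and C3–C4 bonds of the cyclobutane makes the two ethynyl groups homotopic, so one operation attaches both arms; the second event joins the mono-arylated diyne to the second bithiophene. The diyne precursor holds all eight core carbons and both stereocentres, which come from a meso anhydride by enantioselective methanolysis and one epimerization.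

Key step: step 4

Assumption on the chemistry: the quinidine-mediated methanolysis of anhydride 1 is assumed to follow the usual sense of this reaction class and leave the free acid on the R carbon; if the opposite sense is found, quinine replaces quinidine and nothing else changes.

Step 1
Reactants: 1 cis-cyclobutane-1,2-dicarboxylic anhydride (3-oxabicyclo[3.2.0]heptane-2,4-dione, meso)
Product: 2 (1R,2S)-2-(methoxycarbonyl)cyclobutane-1-carboxylic acid (cis hemiester)
Conditions: quinidine (1.1 equiv), MeOH (3 equiv), toluene, −55 °C, 60 h; aq. HCl wash (quinidine recovered)
Reagents that add atoms: methanol, CO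
Why: Alkaloid-mediated enantioselective alcoholysis of a meso anhydride (desymmetrization), in which quinidine acts as a chiral general base that delivers methanol to one of the two enantiotopic carbonyl groups, so that the two existing cis stereocentres become distinguishable (acid-bearing carbon R, ester-bearing carbon S).

Step 2
Reactants: 2 (1R,2S)-2-(methoxycarbonyl)cyclobutane-1-carboxylic acid
Product: 4 dimethyl (1R,2R)-cyclobutane-1,2-dicarboxylate, via trans hemiester 3 (not isolated)
Conditions: NaOMe (3 equiv), MeOH, reflux; then HCl in MeOH (excess), reflux; chromatography to remove any meso cis diester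
Reagents that add atoms: methanol, CO
Why: Thermodynamic epimerization followed by Fischer esterification, in which methoxide enolises only the ester-bearing carbon (the α-position of the carboxylate is shielded by its negative charge), reprotonation gives the more stable trans isomer so that C2 is set R relative to the untouched C1, and only then are the two ends made alike under acid, where no enolisation occurs.

Step 3
Reactants: 4 dimethyl (1R,2R)-cyclobutane-1,2-dicarboxylate
Product: 6 (1R,2R)-1,2-diethynylcyclobutane, via dialdehyde 5 (not isolated)
Conditions: i-Bu2AlH (2.2 equiv), CH2Cl2, −78 °C; then MeOH, K2CO3, dimethyl (1-diazo-2-oxopropyl)phosphonate (2.6 equiv), −78 °C to rt; Rochelle-salt work-up, pentane extraction, solution concentrated cold and used directly (volatile)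
Reagents that add atoms: dimethyl (1-diazo-2-oxopropyl)phosphonate (Bestmann–Ohira reagent), CC(=O)C(=[N+]=[N-])P(=O)(OC)OC
Why: One-pot partial reduction and Seyferth–Gilbert homologation with the Bestmann–Ohira reagent, in which the tetrahedral aluminium hemiacetals hold the aldehyde oxidation level at −78 °C, methanolysis frees dialdehyde 5 in the presence of the diazophosphonate anion, and both formyl groups become ethynyl groups without touching the ring stereocentres, since the trans dialdehyde is the stable isomer and enolisation exocyclic to a four-membered ring is slow.

Step 4
Reactants: 6 (1R,2R)-1,2-diethynylcyclobutane; 7 5-bromo-2,2'-bithiophene (2.2 equiv)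
Product: 9 cardopatine, via monoarylated diyne 8 (not isolated)
Conditions: Pd(PhCN)2Cl2 (4 mol %), [HP(t-Bu)3]BF4 (8 mol %), CuI (4 mol %), i-Pr2NH, dioxane (degassed), rt, dark
Reagents that add atoms: none
Why: Twofold Sonogashira coupling: zerovalent palladium, formed in the flask from Pd(PhCN)2Cl2 and P(t-Bu)3, adds oxidatively into the C5–Br bond of 7, the copper acetylide made from a terminal alkyne of 6 with CuI and the amine transmetalates, and reductive elimination forms the C(sp)–C5(thienyl) bond; the first cycle gives 8, and the second joins the remaining alkyne terminus of 8 to C5 of a second molecule of 7. The closest known reaction type is the room-temperature Sonogashira coupling of alkyl-substituted terminal alkynes with electron-rich aryl and 2-thienyl bromides under Pd/P(t-Bu)3 catalysis. No ring is closed and no stereocentre is formed; C1 and C2 of the cyclobutane are spectators, their propargylic C–H bonds being far too weakly acidic for the amine base. The step needs cross-coupling to win over oxidative alkyne homocoupling and needs both alkynes to react: oxygen is excluded, 7 is in excess, and the C2 axis of 6 makes the two alkynes equivalent, so the second coupling should be no harder than the first. Site selectivity on the heteroarene is fixed by the single C–Br bond of 7, and the trans arrangement holds the two alkynes too far apart for intramolecular carbopalladation.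

Compound list
1 | cis-cyclobutane-1,2-dicarboxylic anhydride (3-oxabicyclo[3.2.0]heptane-2,4-dione, meso) | O=C1[C@@H]2CC[C@@H]2C(=O)O1 | starting material
2 | (1R,2S)-2-(methoxycarbonyl)cyclobutane-1-carboxylic acid | OC(=O)[C@@H]1CC[C@@H]1C(=O)OC | intermediate
3 | (1R,2R)-2-(methoxycarbonyl)cyclobutane-1-carboxylic acid | OC(=O)[C@@H]1CC[C@H]1C(=O)OC | intermediate
4 | dimethyl (1R,2R)-cyclobutane-1,2-dicarboxylate | COC(=O)[C@@H]1CC[C@H]1C(=O)OC | intermediate
5 | (1R,2R)-cyclobutane-1,2-dicarbaldehyde | O=C[C@@H]1CC[C@H]1C=O | intermediate
6 | (1R,2R)-1,2-diethynylcyclobutane | C#C[C@@H]1CC[C@H]1C#C | intermediate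
7 | 5-bromo-2,2'-bithiophene | Brc1ccc(-c2cccs2)s1 | starting material
8 | 5-{[(1R,2R)-2-ethynylcyclobutyl]ethynyl}-2,2'-bithiophene | C#C[C@@H]1CC[C@H]1C#Cc1ccc(-c2cccs2)s1 | intermediate
9 | cardopatine, (1R,2R)-1,2-bis[(2,2'-bithiophen-5-yl)ethynyl]cyclobutane | C(#C[C@@H]1CC[C@H]1C#Cc1ccc(-c2cccs2)s1)c1ccc(-c2cccs2)s1 | target

Total step count: 4
Longest linear sequence: 4 steps (from anhydride 1)

Steps most likely to fail

Step 3. The aluminium hemiacetals may collapse early and be reduced on to the alcohol, or one ester may stay untouched. The free dialdehyde may lose configuration by enolisation in basic methanol, and the volatile hydrocarbon product may be lost on concentration. The fallback sets out from diester 4 and comes back at diyne 6. LiAlH4 in THF at 0 °C should reduce 4 to (1R,2R)-cyclobutane-1,2-diyldimethanol F1. Swern oxidation ((COCl)2, DMSO, Et3N, CH2Cl2, −78 °C) should give dialdehyde 5, used crude and at once. Lithiated trimethylsilyldiazomethane (Me3SiCHN2, n-BuLi, THF, −78 °C to rt; Colvin rearrangement) should then turn both formyl groups into ethynyl groups in an aprotic medium, giving 6.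

Step 2. Equilibration may be slow or incomplete because the enolate has to form next to a carboxylate. Unepimerised material is carried into meso diester, and exchange of the ester position through the anhydride would erode optical purity. The fallback sets out from cis hemiester 2 and comes back at diyne 6. Amide coupling (MeNHOMe·HCl, EDC·HCl, N-methylmorpholine, CH2Cl2, 0 °C to rt) should give methyl (1S,2R)-2-[methoxy(methyl)carbamoyl]cyclobutane-1-carboxylate F2. Catalytic NaOMe in MeOH at rt should then epimerize the ester-bearing carbon alone, since the amide α-hydrogen is several pK units less acidic and no carboxylate is present. This should give the trans isomer methyl (1R,2R)-2-[methoxy(methyl)carbamoyl]cyclobutane-1-carboxylate F3. Both the ester and the Weinreb amide of F3 are reduced to the aldehyde level by i-Bu2AlH at −78 °C, so the one-pot protocol of step 3 should take F3 through dialdehyde 5 to 6.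

Step 4. Oxidative homocoupling of the terminal alkynes may give oligomers, the sequence may stall after the first coupling, and diyne may evaporate before it couples. The fallback sets out from dialdehyde 5 (made in isolable form from 4 through diol F1, as in the fallback to step 3) and comes back at target 9. Ramirez olefination (CBr4, PPh3, CH2Cl2, 0 °C) should give (1R,2R)-1,2-bis(2,2-dibromoethenyl)cyclobutane F4. Heating F4 with tributyl(2,2'-bithiophen-5-yl)stannane (CCCC[Sn](CCCC)(CCCC)c1ccc(-c2cccs2)s1, 2.4 equiv), Pd2(dba)3, tri(2-furyl)phosphine and i-Pr2NEt in DMF at 80 °C should effect the known tandem Stille coupling and dehydrobromination of 1,1-dibromoalkenes, which leads directly to internal alkynes. This forms the same two C(sp)–C5(thienyl) bonds from a non-volatile precursor and without copper.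

Further compounds
F1 | step 3 | (1R,2R)-cyclobutane-1,2-diyldimethanol | OC[C@@H]1CC[C@H]1CO
F2 | step 2 | methyl (1S,2R)-2-[methoxy(methyl)carbamoyl]cyclobutane-1-carboxylate | CON(C)C(=O)[C@@H]1CC[C@@H]1C(=O)OC
F3 | step 2 | methyl (1R,2R)-2-[methoxy(methyl)carbamoyl]cyclobutane-1-carboxylate | CON(C)C(=O)[C@@H]1CC[C@H]1C(=O)OC
F4 | step 4 | (1R,2R)-1,2-bis(2,2-dibromoethenyl)cyclobutane | BrC(Br)=C[C@@H]1CC[C@H]1C=C(Br)Br
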